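**Retrosynthetic overview**
- The target is traced back (desilylation, then ozonolysis) to a silyl-protected bis-anhydride whose 2-oxohexyl ketone is masked as a 2-butylallyl group.
- Ring A and ring B are both opened to alkynes: a skipped 1,5-diyne plus four CO2. The two rings form together in one electroreductive nickel-catalysed carboxylation, the last skeleton-building event.
- The diyne is cut at the CH2–C(sp) bond beside the stereocentre: a primary alkyl radical (light-driven loss of CO2 from a β-alkynyl carboxylic acid) plus an alkynyl sulfone carrying the silyloxymethyl arm.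
- The acid comes from malonate SN2 with inversion on the mesylate of a purchased enantiopure propargylic alcohol, the source of the only stereocentre, after copper-catalysed allylation of its alkyne.

Assumption: the natural product is the open hydroxymethyl bis-anhydride exactly as drawn (not a lactone tautomer), so the last step is run anhydrous and non-basic.

**Step 1**
Reactants: 1 3-chloro-2-(chloromethyl)prop-1-ene (3 equiv); 2 n-propylmagnesium bromide
Product: 3 2-(chloromethyl)hex-1-ene
Conditions: Li2CuCl4 (2 mol %), THF, −30 to 0 °C, slow addition of 2; fractional distillation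
Reagents that add atoms: none
Why: Copper-catalysed allylic substitution of a Grignard reagent (SN2 and SN2' give the same product on this symmetrical dichloride); the excess of 1 suppresses double substitution.

**Step 2**
Reactants: 4 (S)-oct-1-yn-3-ol; 3 2-(chloromethyl)hex-1-ene
Product: 5 (6S)-10-methylidenetetradec-7-yn-6-ol
Conditions: CuI (10 mol %), K2CO3, n-Bu4NCl, DMF, rt
Reagents that add atoms: none
Why: Copper-catalysed coupling of a terminal alkyne with an allylic halide (Jeffery conditions) via the copper acetylide; the carbinol stereocentre is not touched.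

**Step 3**
Reactants: 5 (6S)-10-methylidenetetradec-7-yn-6-ol; 6 dimethyl malonate
Product: 8 dimethyl 2-[(6S)-10-methylidenetetradec-7-yn-6-yl]propanedioate, via mesylate 7 (not isolated)
Conditions: MsCl, Et3N, THF, −20 °C; filter; then NaCH(CO2Me)2 (from 6 and NaH, 2.5 equiv), THF–DMF, 50 °C
Reagents that add atoms: none
Why: SN2 alkylation of the soft malonate anion on the activated secondary propargylic mesylate (malonic ester synthesis) with Walden inversion sets the stereocentre of the target; the descriptor stays S only because the malonyl carbon ranks below the alkynyl carbon, whereas oxygen ranked above it.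

**Step 4**
Reactants: 8 dimethyl 2-[(6S)-10-methylidenetetradec-7-yn-6-yl]propanedioate
Product: 10 (3S)-7-methylidene-3-pentylundec-4-ynoic acid, via malonic diacid 9 (not isolated)
Conditions: LiOH, THF–H2O, 40 °C; 2 M HCl; then xylene, 140 °C
Reagents that add atoms: lithium hydroxide, [Li+].[OH-]
Why: Saponification and thermal decarboxylation of the malonic acid (malonic ester synthesis); the stereocentre carries no acidic hydrogen and is unchanged.

**Step 5**
Reactants: 11 tert-butyl(diphenyl)(prop-2-yn-1-yloxy)silane; 12 sodium 4-methylbenzenesulfinate (TolSO2Na)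
Product: 14 tert-butyl{[3-(4-methylbenzenesulfonyl)prop-2-yn-1-yl]oxy}diphenylsilane, via iodovinyl sulfone 13 (not isolated)
Conditions: I2 (1.5 equiv), EtOAc–H2O, rt; Na2S2O3 wash; then K2CO3, acetone, 56 °C
Reagents that add atoms: none
Why: Radical iodosulfonylation of the terminal alkyne by sulfonyl iodide formed in the flask (anti addition), then base-induced dehydroiodination to the acetylenic sulfone.

**Step 6**
Reactants: 10 (3S)-7-methylidene-3-pentylundec-4-ynoic acid; 14 tert-butyl{[3-(4-methylbenzenesulfonyl)prop-2-yn-1-yl]oxy}diphenylsilane (1.5 equiv)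
Product: 16 tert-butyl{[(5S)-9-methylidene-5-pentyltrideca-2,6-diyn-1-yl]oxy}diphenylsilane, via N-acyloxyphthalimide 15 (not isolated)
Conditions: N-hydroxyphthalimide, DIC, DMAP (5 mol %), CH2Cl2, rt; then 14, Ru(bpy)3(PF6)2 (1 mol %), Hantzsch ester (1.5 equiv), i-Pr2NEt, 450 nm LEDs, rt
Reagents that add atoms: none
Why: Photoredox decarboxylative alkynylation: single-electron reduction of the redox-active ester releases CO2 and a primary radical, which adds to the sulfonyl-bearing alkyne carbon and expels the sulfonyl radical. The radical sits one carbon from the stereocentre and its only neighbour is an alkyne, a poor 3-exo acceptor, so configuration is kept and no 1,2-shift occurs; this is why the coupling precedes ring formation.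

**Step 7**
Reactants: 16 tert-butyl{[(5S)-9-methylidene-5-pentyltrideca-2,6-diyn-1-yl]oxy}diphenylsilane
Product: 18 3-{[tert-butyl(diphenyl)silyl]oxymethyl}-4-{(2S)-2-[4-(2-methylidenehexyl)-2,5-dioxo-2,5-dihydrofuran-3-yl]heptyl}furan-2,5-dione, via tetra-acid 17 (not isolated)
Conditions: undivided cell, Mg anode, carbon-felt cathode, Ni(acac)2 (20 mol %), 2,2'-bipyridine (20 mol %), MgBr2 (1 equiv), n-Bu4NBF4, CO2 (1 atm), DMF, 5 mA cm−2, 5–6 F mol−1, rt; then cold 2 M HCl; toluene azeotrope, 50 °C
Reagents that add atoms: carbon dioxide, O=C=O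
Why: Proposed new method: electroreductive nickel-catalysed double carboxylation of each internal alkyne, in which cathodically generated zerovalent nickel–bipyridine couples alkyne and CO2 to an oxanickelacyclopentenone, magnesium ions from the sacrificial anode open its Ni–O bond, and a further cathodic electron makes the alkenylnickel insert a second CO2 on the same side, giving the cis dicarboxylate that closes to the anhydride on acidification (both rings form here, the stereocentre is not involved); the closest known reaction types are the Ni(acac)2(bpy)/Zn/MgBr2 double carboxylation of internal alkynes and the nickel–bipyridine electrocarboxylation of alkynes with a magnesium anode, which normally stops at the mono-acid.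

**Step 8**
Reactants: 18 3-{[tert-butyl(diphenyl)silyl]oxymethyl}-4-{(2S)-2-[4-(2-methylidenehexyl)-2,5-dioxo-2,5-dihydrofuran-3-yl]heptyl}furan-2,5-dione
Product: 20 3-{[tert-butyl(diphenyl)silyl]oxymethyl}-4-{(2S)-2-[2,5-dioxo-4-(2-oxohexyl)-2,5-dihydrofuran-3-yl]heptyl}furan-2,5-dione, via ozonide 19 (not isolated)
Conditions: O3, CH2Cl2, −78 °C (Sudan red end point); then PPh3, −78 °C to rt
Reagents that add atoms: ozone, [O-][O+]=O
Why: Ozonolysis (Criegee mechanism) cleaves only the electron-rich 1,1-disubstituted alkene; the electron-poor tetrasubstituted anhydride alkenes are inert at −78 °C. The ozonide forms as both epimers at its acetal carbon, which is destroyed on reduction.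

**Step 9**
Reactants: 20 3-{[tert-butyl(diphenyl)silyl]oxymethyl}-4-{(2S)-2-[2,5-dioxo-4-(2-oxohexyl)-2,5-dihydrofuran-3-yl]heptyl}furan-2,5-dione
Product: 21 3-(hydroxymethyl)-4-{(2S)-2-[2,5-dioxo-4-(2-oxohexyl)-2,5-dihydrofuran-3-yl]heptyl}furan-2,5-dione
Conditions: HF·pyridine, THF, 0 °C to rt; dilute with EtOAc, cold water wash
Reagents that add atoms: none
Why: Fluoride-mediated silyl ether cleavage under acidic, non-nucleophilic conditions leaves both anhydrides and the ketone intact; the freed hydroxyl cannot attack the ring carbonyl directly (that would need a bridgehead alkene), so the open form persists.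

**Compound list**
1 | 3-chloro-2-(chloromethyl)prop-1-ene | C=C(CCl)CCl | starting material
2 | n-propylmagnesium bromide | CCC[Mg]Br | starting material
3 | 2-(chloromethyl)hex-1-ene | C=C(CCl)CCCC | intermediate
4 | (S)-oct-1-yn-3-ol | CCCCC[C@H](O)C#C | starting material
5 | (6S)-10-methylidenetetradec-7-yn-6-ol | CCCCC[C@H](O)C#CCC(=C)CCCC | intermediate
6 | dimethyl malonate | COC(=O)CC(=O)OC | starting material
7 | (6S)-10-methylidenetetradec-7-yn-6-yl methanesulfonate | CCCCC[C@H](OS(C)(=O)=O)C#CCC(=C)CCCC | intermediate
8 | dimethyl 2-[(6S)-10-methylidenetetradec-7-yn-6-yl]propanedioate | CCCCC[C@@H](C(C(=O)OC)C(=O)OC)C#CCC(=C)CCCC | intermediate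
9 | 2-[(6S)-10-methylidenetetradec-7-yn-6-yl]propanedioic acid | CCCCC[C@@H](C(C(=O)O)C(=O)O)C#CCC(=C)CCCC | intermediate
10 | (3S)-7-methylidene-3-pentylundec-4-ynoic acid | CCCCC[C@@H](CC(=O)O)C#CCC(=C)CCCC | intermediate
11 | tert-butyl(diphenyl)(prop-2-yn-1-yloxy)silane | C#CCO[Si](c1ccccc1)(c1ccccc1)C(C)(C)C | starting material
12 | sodium 4-methylbenzenesulfinate | Cc1ccc(cc1)S(=O)[O-].[Na+] | starting material
13 | tert-butyl{[(2E)-2-iodo-3-(4-methylbenzenesulfonyl)prop-2-en-1-yl]oxy}diphenylsilane | CC(C)(C)[Si](OC/C(I)=C\S(=O)(=O)c1ccc(C)cc1)(c1ccccc1)c1ccccc1 | intermediate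
14 | tert-butyl{[3-(4-methylbenzenesulfonyl)prop-2-yn-1-yl]oxy}diphenylsilane | CC(C)(C)[Si](OCC#CS(=O)(=O)c1ccc(C)cc1)(c1ccccc1)c1ccccc1 | intermediate
15 | 1,3-dioxoisoindolin-2-yl (3S)-7-methylidene-3-pentylundec-4-ynoate | CCCCC[C@@H](CC(=O)ON1C(=O)c2ccccc2C1=O)C#CCC(=C)CCCC | intermediate
16 | tert-butyl{[(5S)-9-methylidene-5-pentyltrideca-2,6-diyn-1-yl]oxy}diphenylsilane | CCCCC[C@@H](CC#CCO[Si](c1ccccc1)(c1ccccc1)C(C)(C)C)C#CCC(=C)CCCC | intermediate
17 | (Z)-2-{[tert-butyl(diphenyl)silyl]oxymethyl}-3-{(2S)-2-[(Z)-1,2-dicarboxy-4-methylideneoct-1-en-1-yl]heptyl}but-2-enedioic acid | CCCCC[C@@H](C/C(C(=O)O)=C(\CO[Si](c1ccccc1)(c1ccccc1)C(C)(C)C)C(=O)O)/C(C(=O)O)=C(\CC(=C)CCCC)C(=O)O | intermediate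
18 | 3-{[tert-butyl(diphenyl)silyl]oxymethyl}-4-{(2S)-2-[4-(2-methylidenehexyl)-2,5-dioxo-2,5-dihydrofuran-3-yl]heptyl}furan-2,5-dione | CCCCC[C@@H](CC1=C(CO[Si](c2ccccc2)(c2ccccc2)C(C)(C)C)C(=O)OC1=O)C1=C(CC(=C)CCCC)C(=O)OC1=O | intermediate
19 | ozonide of 18: 3-{[tert-butyl(diphenyl)silyl]oxymethyl}-4-{(2S)-2-[4-[(3-butyl-1,2,4-trioxolan-3-yl)methyl]-2,5-dioxo-2,5-dihydrofuran-3-yl]heptyl}furan-2,5-dione (both epimers at the trioxolane carbon) | CCCCC[C@@H](CC1=C(CO[Si](c2ccccc2)(c2ccccc2)C(C)(C)C)C(=O)OC1=O)C1=C(CC2(CCCC)OCOO2)C(=O)OC1=O | intermediate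
20 | 3-{[tert-butyl(diphenyl)silyl]oxymethyl}-4-{(2S)-2-[2,5-dioxo-4-(2-oxohexyl)-2,5-dihydrofuran-3-yl]heptyl}furan-2,5-dione | CCCCC[C@@H](CC1=C(CO[Si](c2ccccc2)(c2ccccc2)C(C)(C)C)C(=O)OC1=O)C1=C(CC(=O)CCCC)C(=O)OC1=O | intermediate
21 | 3-(hydroxymethyl)-4-{(2S)-2-[2,5-dioxo-4-(2-oxohexyl)-2,5-dihydrofuran-3-yl]heptyl}furan-2,5-dione | CCCCC[C@@H](CC1=C(CO)C(=O)OC1=O)C1=C(CC(=O)CCCC)C(=O)OC1=O | target

**Step count and risks**
Total step count: 9. Longest linear sequence: 8 steps (steps 1, 2, 3, 4, 6, 7, 8, 9, from 1 and 2); step 5 is a one-step side branch.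

Most likely to fail, first: step 7, the new electrochemical fourfold carboxylation. Adventitious protons can intercept the alkenylnickel to give acrylic acids, one alkyne may react incompletely, and the alkenylnickel next to the silyloxymethyl group could lose silanolate. The fallback leaves electrolysis for the published stoichiometric-metal reductive carboxylation. It sets out from 16 and comes back at 18: Ni(acac)2(bpy) (20 mol %), Zn powder and MgBr2 (6 equiv each), 4 Å molecular sieves, CO2 (1 atm), DMF, rt, then the same acid work-up through 17. No new compound arises (F0).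

Second: step 6. Addition of an unstabilised primary radical to an alkyl-type alkynyl sulfone can be slow, and reduction of the radical to the alkane competes. The fallback replaces radical alkynylation by polar acetylide alkylation. It sets out from 10 and comes back at 16: 10 is converted to 15 as before, and 15 undergoes the known visible-light iododecarboxylation (LiI, PPh3 catalytic, 456 nm, acetone) to the primary iodide (6R)-6-(iodomethyl)-10-methylidenetetradec-7-yne F1. F1 is then alkylated with the lithium acetylide of 11 (n-BuLi, THF–DMPU, −78 °C to rt) to give 16.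

Third: step 3. Elimination to the enyne, SN2' attack to an allene, or partial ionisation of the propargylic mesylate would cost yield or enantiopurity. The fallback is a Mitsunobu carbon alkylation, also with inversion. It sets out from 5 and comes back at 9: 5 reacts with triethyl methanetricarboxylate, PMe3 and 1,1'-(azodicarbonyl)dipiperidine in toluene to give triethyl (2R)-6-methylidene-2-pentyldec-3-yne-1,1,1-tricarboxylate F2. Saponification (NaOH, aqueous EtOH) and acidification give (2R)-6-methylidene-2-pentyldec-3-yne-1,1,1-tricarboxylic acid F3, which loses CO2 at room temperature to 9 and continues as in step 4.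

**Further compounds**
F0 | step 7 | none | none
F1 | step 6 | (6R)-6-(iodomethyl)-10-methylidenetetradec-7-yne | CCCCC[C@@H](CI)C#CCC(=C)CCCC
F2 | step 3 | triethyl (2R)-6-methylidene-2-pentyldec-3-yne-1,1,1-tricarboxylate | CCCCC[C@@H](C(C(=O)OCC)(C(=O)OCC)C(=O)OCC)C#CCC(=C)CCCC
F3 | step 3 | (2R)-6-methylidene-2-pentyldec-3-yne-1,1,1-tricarboxylic acid | CCCCC[C@@H](C(C(=O)O)(C(=O)O)C(=O)O)C#CCC(=C)CCCC
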